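Numbering runs from the ester carbon C1 to the brominated carbon C20, and the oxolane oxygen bridges C5 and C8. The retrosynthesis cuts, in order: C10–C11 (alkyne–alkenyl coupling), C9≡C10 (one-carbon alkynylation of a C9 aldehyde), C3–C4 (radical addition of a C4 iodide to methyl acrylate), then O–C8 of the ring.
Enabling feature: with both side chains trimmed to CH2OH, the trans-2,5-disubstituted oxolane unit C4–C9 is C2-symmetric. Its two arms are therefore homotopic, and the unit maps onto achiral meso-1,2:5,6-diepoxyhexane by keeping C5 and inverting C8.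
Forward order: meso dibromo diester to meso diepoxide, then the only ring closes in the desymmetrising hydrolysis–cyclisation. C1–C3 are added to one arm, the other arm becomes the C9≡C10 alkyne, and the C11–C20 bromo iodo diene (from deca-1,9-diyne) is joined last.
Stereochemistry: C5 comes from the cobalt catalyst's choice between the two enantiotopic oxiranes, and C8 from the stereospecific SN2 ring closure. Both E-alkenes come from syn-hydrozirconation followed by halogenolysis with retention.

Key step: step 3

Remark: salen stands for the dianion of N,N'-bis(3,5-di-tert-butylsalicylidene)cyclohexane-1,2-diamine; the (R,R)-complex is taken to be the enantiomer that hydrolyses (S)-configured alkyl oxiranes and spares the (R)-ones, as in kinetic resolutions of 1-alkene oxides.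

Step 1
Reactants: 1 diethyl (2R,5S)-2,5-dibromohexanedioate (meso, commercial)
Product: 2 (2R,5S)-2,5-dibromohexane-1,6-diol (meso)
Conditions: i-Bu2AlH (5 equiv), CH2Cl2, −78 °C to 0 °C; aq. potassium sodium tartrate
Reagents that add atoms: none
Why: Ester reduction with the electrophilic, non-basic hydride i-Bu2AlH, a known way from 2-bromo esters to 2-bromo alcohols, should take both esters to CH2OH without displacing bromide or enolising the carbonyl, so the two bromine-bearing stereocentres and the meso relationship are carried through unchanged.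

Step 2
Reactants: 2 (2R,5S)-2,5-dibromohexane-1,6-diol
Product: 3 (2R,2'S)-2,2'-(ethane-1,2-diyl)bis(oxirane) (meso-1,2:5,6-diepoxyhexane)
Conditions: powdered KOH (2.5 equiv), Et2O, 0 °C to rt; filtration, distillation
Reagents that add atoms: none
Why: Double intramolecular Williamson closure (halohydrin-to-epoxide reaction) in which each alkoxide displaces its neighbouring bromide from the rear, so both centres invert (R to S and S to R) and the diepoxide remains the meso R,S isomer.

Step 3
Reactants: 3 (2R,2'S)-2,2'-(ethane-1,2-diyl)bis(oxirane)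
Product: 5 [(2S,5S)-oxolane-2,5-diyl]dimethanol, via epoxy diol 4 (not isolated)
Conditions: (R,R)-(salen)Co(OAc) (trivalent cobalt, 1–2 mol%), H2O (1.0 equiv), THF, 0 °C to rt; then camphor-10-sulfonic acid (5 mol%), CH2Cl2, rt
Reagents that add atoms: water, O
Why: Two (salen)Co units act together as in the hydrolytic kinetic resolution of terminal epoxides: one binds the (S)-oxirane of 3 as a Lewis acid and a (salen)Co–OH unit hands hydroxide to its CH2 carbon, so the C5–O bond is never broken and epoxy diol 4 is S at C5. The closest known reaction types are that kinetic resolution, the (salen)Co-catalysed hydrolytic desymmetrisation of centrosymmetric bis-epoxides, and the acid-catalysed cyclisation of 4,5-epoxy alcohols to 2-(hydroxymethyl)oxolanes. The oxolane then closes in the 5-exo-tet mode, the C5 hydroxyl attacking the internal carbon C8 of the remaining (R)-oxirane anti to the departing oxygen, which inverts C8 to S and so converts the R,S pair of 3 into the S,S pair of the trans diol 5. C5 is therefore controlled by the catalyst (choice between enantiotopic oxiranes) and C8 by the stereospecific SN2 opening. The surviving (R)-oxirane is mismatched with the (R,R)-catalyst, which holds back both a second hydrolysis and cobalt-assisted 6-endo attack at its CH2 group, and the Brønsted acid added at the end favours the better aligned 5-exo path over 6-endo closure and over 6-exo attack by the primary hydroxyl. Epoxy diol arising from the wrong oxirane keeps a matched (S)-oxirane and should be hydrolysed on to the water-soluble meso tetraol, an error-correcting feature that should raise the enantiomeric purity of 5.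

Step 4
Reactants: 5 [(2S,5S)-oxolane-2,5-diyl]dimethanol
Product: 6 [(2S,5S)-5-(iodomethyl)oxolan-2-yl]methanol
Conditions: 5 (1.5 equiv), PPh3 (1.0 equiv), imidazole (1.2 equiv), I2 (1.0 equiv), THF, 0 °C to rt; unreacted 5 recovered
Reagents that add atoms: iodine, [I][I]
Why: Appel-type iodination (PPh3/I2/imidazole, Garegg–Samuelsson conditions) of a primary alcohol by SN2 at CH2, in which the homotopic arms of C2-symmetric 5 allow only one iodo alcohol, the ring stereocentres are not touched, and the trans arrangement keeps the free hydroxyl from displacing the iodide.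

Step 5
Reactants: 6 [(2S,5S)-5-(iodomethyl)oxolan-2-yl]methanol; 7 methyl prop-2-enoate (methyl acrylate, commercial, 5 equiv)
Product: 8 methyl 4-[(2R,5S)-5-(hydroxymethyl)oxolan-2-yl]butanoate
Conditions: Bu3SnH (1.2 equiv, syringe pump), AIBN (10 mol%), toluene (0.05 M), 80 °C
Reagents that add atoms: none
Why: Giese reaction in which the stannyl radical abstracts iodine, the nucleophilic primary C4 radical adds to the β-carbon of the electron-poor acrylate to forge C3–C4 and the α-ester radical is capped by Bu3SnH, while the ring C–O bond β to the radical does not fragment, the free hydroxyl is inert to carbon radicals and no stereocentre takes part.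

Step 6
Reactants: 8 methyl 4-[(2R,5S)-5-(hydroxymethyl)oxolan-2-yl]butanoate
Product: 9 methyl 4-[(2R,5S)-5-formyloxolan-2-yl]butanoate
Conditions: TEMPO (10 mol%), PhI(OAc)2 (1.1 equiv), dry CH2Cl2, rt
Reagents that add atoms: none
Why: Oxoammonium (TEMPO/PhI(OAc)2) oxidation of a primary alcohol, which stops at the aldehyde in the absence of water and runs without base, so the ester survives and the now enolisable C8 centre keeps its configuration.

Step 7
Reactants: 9 methyl 4-[(2R,5S)-5-formyloxolan-2-yl]butanoate (crude, used at once)
Product: 10 methyl 4-[(2R,5S)-5-ethynyloxolan-2-yl]butanoate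
Conditions: dimethyl (1-diazo-2-oxopropyl)phosphonate (1.3 equiv), K2CO3 (2 equiv), MeOH, 0 °C to rt
Reagents that add atoms: dimethyl (1-diazo-2-oxopropyl)phosphonate, COP(=O)(OC)C(=[N+]=[N-])C(C)=O
Why: Ohira–Bestmann variant of the Seyferth–Gilbert homologation, in which methanolysis frees the diazomethylphosphonate anion, this olefinates the aldehyde to a diazoalkene that loses N2 and rearranges by 1,2-hydrogen shift to the terminal alkyne, addition to the unhindered aldehyde at 0 °C is expected to outrun enolisation at C8, and methoxide exchange at the methyl ester is degenerate.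

Step 8
Reactants: 11 deca-1,9-diyne (commercial, 3 equiv)
Product: 13 (1E)-1-bromodec-1-en-9-yne, via alkenylzirconocene 12 (not isolated)
Conditions: Cp2Zr(H)Cl (1.0 equiv), CH2Cl2, rt; then NBS (1.05 equiv), 0 °C; excess 11 distilled off and reused
Reagents that add atoms: N-bromosuccinimide, O=C1CCC(=O)N1Br
Why: Hydrozirconation followed by bromodezirconation, in which Cp2Zr(H)Cl adds syn across one terminal alkyne with zirconium at the terminal carbon and NBS cleaves the carbon–zirconium bond with retention to give only the E-bromoalkene, while the excess of volatile 11 limits reaction at both ends.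

Step 9
Reactants: 13 (1E)-1-bromodec-1-en-9-yne
Product: 15 (1E,9E)-1-bromo-10-iododeca-1,9-diene, via alkenylzirconocene 14 (not isolated)
Conditions: Cp2Zr(H)Cl (1.1 equiv), CH2Cl2, 0 °C to rt, dark; then I2 (1.1 equiv), 0 °C
Reagents that add atoms: iodine, [I][I]
Why: Second hydrozirconation, now with iododezirconation, in which the terminal alkyne is hydrozirconated far faster than a 1,2-disubstituted alkene so that the bromoalkene should stay untouched, and syn addition plus retentive cleavage by I2 fixes the E geometry of the iodoalkene.

Step 10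
Reactants: 10 methyl 4-[(2R,5S)-5-ethynyloxolan-2-yl]butanoate; 15 (1E,9E)-1-bromo-10-iododeca-1,9-diene (1.1 equiv)
Product: 16 mutafuran C, methyl 4-{(2R,5S)-5-[(3E,11E)-12-bromododeca-3,11-dien-1-yn-1-yl]oxolan-2-yl}butanoate
Conditions: PdCl2(PPh3)2 (3 mol%), CuI (6 mol%), Et3N (3 equiv), degassed THF, rt
Reagents that add atoms: none
Why: Sonogashira coupling in which zerovalent palladium inserts at room temperature into the alkenyl carbon–iodine bond much faster than into the alkenyl carbon–bromine bond, the copper acetylide of 10 transmetallates and reductive elimination forms C10–C11 with retention of the E geometry, leaving bromoalkene, ester and both ring stereocentres untouched.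

Compound list
1 | diethyl (2R,5S)-2,5-dibromohexanedioate (meso) | CCOC(=O)[C@H](Br)CC[C@H](Br)C(=O)OCC | starting material
2 | (2R,5S)-2,5-dibromohexane-1,6-diol (meso) | OC[C@H](Br)CC[C@H](Br)CO | intermediate
3 | (2R,2'S)-2,2'-(ethane-1,2-diyl)bis(oxirane) (meso-1,2:5,6-diepoxyhexane) | C1O[C@H]1CC[C@@H]1CO1 | intermediate
4 | (2S)-4-[(2R)-oxiran-2-yl]butane-1,2-diol | OC[C@@H](O)CC[C@@H]1CO1 | intermediate
5 | [(2S,5S)-oxolane-2,5-diyl]dimethanol | OC[C@@H]1CC[C@@H](CO)O1 | intermediate
6 | [(2S,5S)-5-(iodomethyl)oxolan-2-yl]methanol | IC[C@@H]1CC[C@@H](CO)O1 | intermediate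
7 | methyl prop-2-enoate (methyl acrylate) | C=CC(=O)OC | starting material
8 | methyl 4-[(2R,5S)-5-(hydroxymethyl)oxolan-2-yl]butanoate | COC(=O)CCC[C@@H]1CC[C@@H](CO)O1 | intermediate
9 | methyl 4-[(2R,5S)-5-formyloxolan-2-yl]butanoate | COC(=O)CCC[C@@H]1CC[C@@H](C=O)O1 | intermediate
10 | methyl 4-[(2R,5S)-5-ethynyloxolan-2-yl]butanoate | COC(=O)CCC[C@@H]1CC[C@@H](C#C)O1 | intermediate
11 | deca-1,9-diyne | C#CCCCCCCC#C | starting material
12 | chlorido[(1E)-dec-1-en-9-yn-1-yl]bis(cyclopentadienyl)zirconium (Cp rings drawn σ-bound in the SMILES) | C#CCCCCCC/C=C/[Zr](Cl)(C1C=CC=C1)C1C=CC=C1 | intermediate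
13 | (1E)-1-bromodec-1-en-9-yne | C#CCCCCCC/C=C/Br | intermediate
14 | [(1E,9E)-10-bromodeca-1,9-dien-1-yl]chloridobis(cyclopentadienyl)zirconium (Cp rings drawn σ-bound in the SMILES) | Br/C=C/CCCCCC/C=C/[Zr](Cl)(C1C=CC=C1)C1C=CC=C1 | intermediate
15 | (1E,9E)-1-bromo-10-iododeca-1,9-diene | I/C=C/CCCCCC/C=C/Br | intermediate
16 | mutafuran C, methyl 4-{(2R,5S)-5-[(3E,11E)-12-bromododeca-3,11-dien-1-yn-1-yl]oxolan-2-yl}butanoate | COC(=O)CCC[C@@H]1CC[C@@H](C#C/C=C/CCCCCC/C=C/Br)O1 | target

Total step count: 10. Longest linear sequence: 8 (steps 1–7 and 10). Steps 8 and 9 build the C11–C20 fragment in parallel.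

Steps most likely to fail

Step 3. The risks are weak discrimination between the enantiotopic oxiranes, hydrolysis running on at the second oxirane, and ring closure drifting towards the six-membered modes. The fallback replaces desymmetrisation by resolution.
- It sets out from 3. The hydrolysis–cyclisation is run without a chiral catalyst in dilute aqueous NaOH at 60 °C. Hydroxide opens one oxirane at CH2 and the alkoxide closes the ring 5-exo with inversion, giving racemic trans-oxolane-2,5-diyldimethanol F1.
- Lipase-catalysed acetylation (Pseudomonas cepacia lipase, vinyl acetate, t-BuOMe, rt) then serves as a kinetic resolution. It is described here for the case that the (2S,5S) enantiomer is the faster one and is carried through to [(2S,5S)-oxolane-2,5-diyl]bis(methylene) diacetate F2.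
- This diacetate is separated from unreacted [(2R,5R)-oxolane-2,5-diyl]dimethanol F3 and methanolysed (K2CO3, MeOH), which returns to the route at 5. Should the enzyme prefer the other enantiomer, 5 is simply the diol left unreacted.

Step 5. The risks are capture of the C4 radical by the stannane before it meets the acrylate, and chain growth by repeated acrylate addition. The fallback forms C3–C4 by ionic displacement instead of radical addition.
- It sets out from 5. Monosilylation (NaH, TBSCl, THF) gives [(2S,5S)-5-({[tert-butyl(dimethyl)silyl]oxy}methyl)oxolan-2-yl]methanol F4.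
- Tf2O and 2,6-lutidine in CH2Cl2 at −78 °C give [(2S,5S)-5-({[tert-butyl(dimethyl)silyl]oxy}methyl)oxolan-2-yl]methyl trifluoromethanesulfonate F5.
- The triflate is alkylated at −78 °C in THF/DMPU with methyl 3-lithioprop-2-ynoate F6 (from methyl prop-2-ynoate and n-BuLi). This gives methyl 4-[(2S,5S)-5-({[tert-butyl(dimethyl)silyl]oxy}methyl)oxolan-2-yl]but-2-ynoate F7.
- Hydrogenation (H2, Pd/C, EtOAc) gives methyl 4-[(2R,5S)-5-({[tert-butyl(dimethyl)silyl]oxy}methyl)oxolan-2-yl]butanoate F8.
- Acid methanolysis of the silyl ether (camphor-10-sulfonic acid, MeOH) returns to the route at 8.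

Step 8. The risks are hydrozirconation at both alkyne termini and a laborious separation of three non-polar products. The fallback postpones the differentiation of the two chain ends to the coupling itself.
- It sets out from 11. Double hydrozirconation (Cp2Zr(H)Cl, 2.2 equiv, CH2Cl2) gives (1E,9E)-deca-1,9-diene-1,10-diylbis[chloridobis(cyclopentadienyl)zirconium] F9. NBS (2.2 equiv) converts it into symmetrical (1E,9E)-1,10-dibromodeca-1,9-diene F10.
- An excess of this dibromide (4 equiv) is coupled with 10 under Sonogashira conditions suited to alkenyl bromides (Pd(PPh3)4, CuI, Et3N, THF, 40 °C). Monocoupling should then prevail and the surplus dibromide is recovered.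
- This returns to the route directly at 16 and makes steps 8 and 9 unnecessary.

Further compounds
F1 | step 3 | racemic trans-oxolane-2,5-diyldimethanol | OC[C@@H]1CC[C@@H](CO)O1.OC[C@H]1CC[C@H](CO)O1
F2 | step 3 | [(2S,5S)-oxolane-2,5-diyl]bis(methylene) diacetate | CC(=O)OC[C@@H]1CC[C@@H](COC(C)=O)O1
F3 | step 3 | [(2R,5R)-oxolane-2,5-diyl]dimethanol | OC[C@H]1CC[C@H](CO)O1
F4 | step 5 | [(2S,5S)-5-({[tert-butyl(dimethyl)silyl]oxy}methyl)oxolan-2-yl]methanol | OC[C@@H]1CC[C@@H](CO[Si](C)(C)C(C)(C)C)O1
F5 | step 5 | [(2S,5S)-5-({[tert-butyl(dimethyl)silyl]oxy}methyl)oxolan-2-yl]methyl trifluoromethanesulfonate | FC(F)(F)S(=O)(=O)OC[C@@H]1CC[C@@H](CO[Si](C)(C)C(C)(C)C)O1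
F6 | step 5 | methyl 3-lithioprop-2-ynoate | [Li]C#CC(=O)OC
F7 | step 5 | methyl 4-[(2S,5S)-5-({[tert-butyl(dimethyl)silyl]oxy}methyl)oxolan-2-yl]but-2-ynoate | COC(=O)C#CC[C@@H]1CC[C@@H](CO[Si](C)(C)C(C)(C)C)O1
F8 | step 5 | methyl 4-[(2R,5S)-5-({[tert-butyl(dimethyl)silyl]oxy}methyl)oxolan-2-yl]butanoate | COC(=O)CCC[C@@H]1CC[C@@H](CO[Si](C)(C)C(C)(C)C)O1
F9 | step 8 | (1E,9E)-deca-1,9-diene-1,10-diylbis[chloridobis(cyclopentadienyl)zirconium] | Cl[Zr](/C=C/CCCCCC/C=C/[Zr](Cl)(C1C=CC=C1)C1C=CC=C1)(C1C=CC=C1)C1C=CC=C1
F10 | step 8 | (1E,9E)-1,10-dibromodeca-1,9-diene | Br/C=C/CCCCCC/C=C/Br
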